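(Readings and results were computed for substances that don't exist, noise included.)

In a one-step world, starting material and second substrate react in a single encounter, and the rate of conversion is κ times the fraction of starting material left times the equivalents of second substrate left, with κ proportional to the enzyme loading.

- dusk: starting material 20 mM; second substrate 1.5 equiv; enzyme 0.0034 mol%; run made earlier
- flask: starting material 20 mM; second substrate 1.50 equiv; enzyme 0.0023 mol%

dusk run (percent of the starting material charged)

| time / min | product / % |
|---|---|
| 1.50 | 7.8 |
| 3.00 | 16.0 |
| 5.00 | 24.4 |
| 6.00 | 28.3 |
| 8.00 | 33.4 |
| 10.0 | 39.8 |

(scatter of a reading: 1 percentage point)

- apparent order in second substrate when 30 % of the starting material are converted (percent change of the rate of making product for one percent more second substrate charged)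
- factor on the rate of making product when 30 % of the starting material are converted if enzyme is charged twice over

- what was read earlier has a scatter of 1 percentage point, one standard deviation
- no earlier run changes the charge of enzyme; that part of a forecast is a guess
- no earlier run changes the charge of second substrate; that part of a forecast is a guess

Integrating that law through the last dusk reading, I read κ = 0.0398 min⁻¹, and scaling by loading gave 0.0269 min⁻¹ for the flask. So I drew the flask's curve starting at a slope of 0.0404 min⁻¹, as a fraction of the charge, and passing 30 % at 9.91 min. I let it bend towards full conversion, since starting material is the limiting reagent, with a third of the second substrate over.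

The order is asked at fixed conversion, where the second substrate left is the charge minus a fixed amount used. Charge over remainder came to 1.25. I called this ratio the leverage: the charge of second substrate divided by what is left of it at the conversion looked at. In my one-step world the order equals the leverage, and the enzyme factor is 2; no earlier run tested either.

The forecast gave an order of 0.6 (0.1 to 1.05) and a factor of 2 (1.7 to 2.2), holding that "One charge of second substrate cannot separate these". My order was higher than its 0.6.

The flask gave an order of 1.2, close to the leverage, and a factor of 2.06.

    starting material + enzyme ⇌ starting complex (K = 21.8 M⁻¹, k = 44400 M⁻¹ s⁻¹)
    ternary complex → enzyme + product (k = 274 s⁻¹)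
    enzyme → spent catalyst (k = 1.37 × 10⁻⁴ s⁻¹)
    second substrate + starting complex ⇌ ternary complex (K = 14.8 M⁻¹, k = 28300 M⁻¹ s⁻¹)

In the flask, the half-life of enzyme by its step to spent catalyst, at 13.4 min, was 84 min, longer than the 9.88 min taken to reach 30 %. At that conversion in the flask, ternary complex held 6.22 % of the catalyst. With twice the second substrate charged, the remainder of second substrate at that conversion was 2.25 times that of the flask, and the factor on the rate was 2.07.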